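## Retrosynthetic overview

1. Eupalmerin acetate ← C13 alcohol (acetylation last) ← one step that forms C1–C14, closing the 14-membered carbocycle and the cis-fused α-methylene-γ-lactone together: a Cr-catalysed intramolecular 2-(alkoxycarbonyl)allylation of an aldehyde (sets C1 and C14).
2. The (Z)-2-(bromomethyl)enoate comes from a terminal alkene by cross-metathesis with methyl 2-(hydroxymethyl)acrylate; the C14 aldehyde comes from a primary TES ether.
3. C6–C7 is made by a B-alkyl Suzuki–Miyaura coupling of a West iodo-epoxide (C1–C6) with an East (E)-vinyl iodide (C7–C14).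
4. East: Sharpless epoxidation of crotyl alcohol and Cu-catalysed epoxide opening set C13 and C12; Zr-catalysed carboalumination sets the 7E alkene. West: carboalumination/Pd allylation of but-3-yn-1-ol, then Shi epoxidation sets C3 and C4.
5. Ring order: oxirane at the fragment stage, then carbocycle and lactone simultaneously in the last C–C bond formation.

Assumption: cembrane numbering is used for locants in the larger intermediates (C1 = ring-fusion CH, C14 = lactone O–CH, C15/C16/C17 = lactone α-carbon, carbonyl and exocyclic CH2). The target is (1S,3R,4R,7E,12S,13R,14R). Catalysts and ligands (Shi ketone, chiral Cr ligand, Ru and Pd complexes) are taken as available and are not counted as steps.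

## Route

**Step 1**
Reactants: 1, 5-chloropent-1-yne
Product: 2, (5-chloropent-1-yn-1-yl)trimethylsilane
Conditions: n-BuLi, THF, −78 °C; TMSCl, −78 °C → rt
Reagents that add atoms: chlorotrimethylsilane, C[Si](C)(C)Cl
Why: Acetylide C-silylation masks the acidic alkyne C–H so the chain can later serve as a Grignard reagent.

**Step 2**
Reactants: 2
Product: 3, (5-iodopent-1-yn-1-yl)trimethylsilane
Conditions: NaI, acetone, reflux
Reagents that add atoms: sodium iodide, [Na+].[I-]
Why: Finkelstein exchange gives the primary iodide, which forms the organomagnesium reagent under mild conditions.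

**Step 3**
Reactants: 4, (E)-but-2-en-1-ol
Product: 5, [(2S,3S)-3-methyloxiran-2-yl]methanol
Conditions: Ti(OiPr)4 (10 mol %), L-(+)-DET (12 mol %), t-BuOOH, 4 Å MS, CH2Cl2, −20 °C
Reagents that add atoms: tert-butyl hydroperoxide, CC(C)(C)OO
Why: Sharpless asymmetric epoxidation; L-(+)-tartrate gives the (2S,3S)-epoxide, whose C2–O becomes the (13R) oxygen and whose C3 becomes C12 after inversion.

**Step 4**
Reactants: 5
Product: 6, triethyl{[(2S,3S)-3-methyloxiran-2-yl]methoxy}silane
Conditions: TESCl, imidazole, CH2Cl2, 0 °C
Reagents that add atoms: chlorotriethylsilane, CC[Si](Cl)(CC)CC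
Why: Silylation of the primary alcohol protects C14–O and biases the next nucleophile toward the distal epoxide carbon.

**Step 5**
Reactants: 3 and 6
Product: 7, (2R,3S)-3-methyl-1-[(triethylsilyl)oxy]-8-(trimethylsilyl)oct-7-yn-2-ol
Conditions: 3, Mg, Et2O, rt; then CuI (10 mol %), 6, THF, −40 → 0 °C
Reagents that add atoms: none
Why: Cu-catalysed SN2 opening of the epoxide by the Grignard reagent at the methyl-bearing carbon (less hindered and not deactivated by the CH2OSi group) inverts that centre to give 12S with Me/OH syn, while C13 is untouched (13R).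

**Step 6**
Reactants: 7
Product: 8, (2R,3S)-3-methyl-1,2-bis[(triethylsilyl)oxy]-8-(trimethylsilyl)oct-7-yne
Conditions: TESOTf, 2,6-lutidine, CH2Cl2, −78 °C
Reagents that add atoms: triethylsilyl triflate, CC[Si](CC)(CC)OS(=O)(=O)C(F)(F)F
Why: Silylation of the secondary alcohol gives a bis-TES diol in which the primary TES ether can later be oxidised selectively.

**Step 7**
Reactants: 8
Product: 9, (2R,3S)-3-methyl-1,2-bis[(triethylsilyl)oxy]oct-7-yne
Conditions: K2CO3, MeOH, 0 °C → rt
Reagents that add atoms: none
Why: Methoxide protodesilylation removes the labile alkynyl TMS group while the O–TES ethers survive.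

**Step 8**
Reactants: 9
Product: 10, (2R,3S,7E)-8-iodo-3,7-dimethyl-1,2-bis[(triethylsilyl)oxy]oct-7-ene
Conditions: AlMe3, Cp2ZrCl2, CH2Cl2, 0 °C → rt; then I2, THF, −30 °C
Reagents that add atoms: trimethylaluminium, C[Al](C)C; iodine, II
Why: Negishi Zr-catalysed carboalumination adds Me–Al syn across the terminal alkyne (Me to the internal carbon), and iodinolysis with retention gives the (E)-vinyl iodide that fixes the 7E geometry.

**Step 9**
Reactants: 11, but-3-yn-1-ol; 12, allyl bromide
Product: 13, (3E)-3-methylhepta-3,6-dien-1-ol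
Conditions: AlMe3 (3 equiv), Cp2ZrCl2 (25 mol %), CH2Cl2, 0 °C → rt; then 12, Pd(PPh3)4 (3 mol %), THF, rt
Reagents that add atoms: trimethylaluminium, C[Al](C)C
Why: Zr-catalysed carboalumination followed by Pd-catalysed alkenylalane–allyl bromide coupling (Negishi) proceeds with retention and gives the (E)-trisubstituted 1,4-diene.

**Step 10**
Reactants: 13
Product: 14, 2-[(2R,3R)-2-methyl-3-(prop-2-en-1-yl)oxiran-2-yl]ethan-1-ol
Conditions: D-fructose-derived Shi ketone (30 mol %), Oxone, K2CO3, Bu4NHSO4, MeCN/DMM/aq. buffer (pH 10.5), 0 °C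
Reagents that add atoms: Oxone (KHSO5), [K+].[O-]S(=O)(=O)OO
Why: Shi asymmetric epoxidation; the chiral dioxirane attacks the electron-rich trisubstituted alkene through the spiro transition state to give the (R,R)-epoxide (3R,4R) and leaves the monosubstituted alkene untouched.

**Step 11**
Reactants: 14
Product: 15, 2-[(2R,3R)-2-methyl-3-(prop-2-en-1-yl)oxiran-2-yl]ethyl methanesulfonate
Conditions: MsCl, Et3N, CH2Cl2, 0 °C
Reagents that add atoms: methanesulfonyl chloride, CS(=O)(=O)Cl
Why: Mesylation activates the primary alcohol under basic conditions that do not disturb the epoxide.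

**Step 12**
Reactants: 15
Product: 16, (2R,3R)-2-(2-iodoethyl)-2-methyl-3-(prop-2-en-1-yl)oxirane
Conditions: NaI, NaHCO3, acetone, 45 °C
Reagents that add atoms: sodium iodide, [Na+].[I-]
Why: Buffered Finkelstein displacement gives the primary iodide needed for lithium–iodine exchange without opening the epoxide.

**Step 13**
Reactants: 16 and 10
Product: 17, open-chain C1–C14 triene: terminal vinyl at C1, (3R,4R)-3,4-epoxide with the C4 methyl, (7E)-alkene with the C8 methyl, (12S)-methyl, (13R)-OTES, C14H2–OTES
Conditions: 16, t-BuLi (2.1 equiv), Et2O, −78 °C; 9-MeO-9-BBN, THF, −78 °C → rt; then 10, PdCl2(dppf) (10 mol %), AsPh3, K3PO4 (aq), DMF, rt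
Reagents that add atoms: none
Why: B-alkyl Suzuki–Miyaura coupling (Marshall's iodide → alkyl borate variant) joins C6 (sp3) to C7 (sp2) with retention of the E geometry, and the conditions tolerate the epoxide, silyl ethers and terminal alkene.

**Step 14**
Reactants: 17; 18, methyl 2-(hydroxymethyl)acrylate
Product: 19, trisubstituted enoate of 17: C1H=C15(CO2Me)–C17H2OH, with the C2 chain cis to CH2OH and trans to CO2Me
Conditions: 18 (6 equiv), Hoveyda–Grubbs II (10 mol %), 1,4-benzoquinone (10 mol %), CH2Cl2, 40 °C
Reagents that add atoms: none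
Why: Olefin cross-metathesis between the only reactive (monosubstituted) alkene and the 1,1-disubstituted acrylate gives the thermodynamically preferred enoate with the chain trans to the ester; the trisubstituted C7=C8 alkene does not react.

**Step 15**
Reactants: 19
Product: 20, allylic bromide: C1H=C15(CO2Me)–C17H2Br, a (Z)-2-(bromomethyl)enoate
Conditions: NBS, Me2S, CH2Cl2, −20 → 0 °C
Reagents that add atoms: N-bromosuccinimide, O=C1CCC(=O)N1Br
Why: Corey–Kim bromination converts the single free (allylic) alcohol into the bromide without touching the epoxide or the trisubstituted alkene.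

**Step 16**
Reactants: 20
Product: 21, bromo aldehyde: C14HO, (13R)-OTES, otherwise as 20
Conditions: (COCl)2, DMSO, CH2Cl2, −78 → −35 °C; i-Pr2NEt, −78 → −20 °C
Reagents that add atoms: none
Why: Direct Swern oxidation of the primary TES ether (cleaved in situ by the chlorosulfonium reagent) gives the α-silyloxy aldehyde while the secondary TES ether stays; the hindered base limits epimerisation and attack on the allylic bromide.

**Step 17**
Reactants: 21
Product: 22, 13-O-deacetyl eupalmerin acetate, the (1S,3R,4R,7E,12S,13R,14R) hydroxy lactone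
Conditions: CrCl2 (15 mol %), chiral oxazoline–sulfonamide ligand L* (18 mol %), proton sponge, Mn, Cp2ZrCl2, LiCl, 2,6-lutidine, MeCN/THF, rt, syringe-pump addition of 21 (final 2 mM); then HF·pyridine/pyridine, THF, 0 °C
Reagents that add atoms: none
Why: Proposed new method: a ligand-controlled, Cr-catalysed (Mn/Cp2ZrCl2 turnover) intramolecular Nozaki–Hiyama–Kishi-type 2-(alkoxycarbonyl)allylation that closes the 14-membered ring; Cr(II) reduces the allylic bromide to a (Z)-2-(methoxycarbonyl)allyl–Cr(III) species (chain cis to CH2Cr), which adds through a six-membered chair transition state with the C2 chain axial to give the 1,14-syn relationship (cis-fused lactone once the C14 alkoxide acylates on the adjacent ester), while the chiral ligand on Cr must direct C1 to the Re face of the (13R)-silyloxy aldehyde to set 14R against the substrate's Felkin/Cornforth preference (ligand antipode chosen by screening on a model α-silyloxy aldehyde); the closest known reactions are the intermolecular Cr-catalysed enantioselective 2-(alkoxycarbonyl)allylation of aldehydes to α-methylene-γ-butyrolactones and stoichiometric CrCl2-mediated allyl bromide–aldehyde macrocyclisations, neither shown as a catalytic, catalyst-controlled macrocyclisation on an α-oxygenated aldehyde; the buffered HF·pyridine stage completes lactonisation and removes the C13 TES group.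

**Step 18**
Reactants: 22
Product: 23, eupalmerin acetate
Conditions: Ac2O, pyridine, DMAP (cat.), CH2Cl2, 0 °C → rt
Reagents that add atoms: acetic anhydride, CC(=O)OC(C)=O
Why: Standard acylation of the only free hydroxyl (C13) under mild basic conditions that the epoxide and α-methylene lactone tolerate.

## Compound list

1 | 5-chloropent-1-yne | `C#CCCCCl` | starting material
2 | (5-chloropent-1-yn-1-yl)trimethylsilane | `C[Si](C)(C)C#CCCCCl` | intermediate
3 | (5-iodopent-1-yn-1-yl)trimethylsilane | `C[Si](C)(C)C#CCCCI` | intermediate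
4 | (E)-but-2-en-1-ol | `C/C=C/CO` | starting material
5 | [(2S,3S)-3-methyloxiran-2-yl]methanol | `OC[C@@H]1O[C@H]1C` | intermediate
6 | triethyl{[(2S,3S)-3-methyloxiran-2-yl]methoxy}silane | `CC[Si](CC)(CC)OC[C@@H]1O[C@H]1C` | intermediate
7 | (2R,3S)-3-methyl-1-[(triethylsilyl)oxy]-8-(trimethylsilyl)oct-7-yn-2-ol | `CC[Si](CC)(CC)OC[C@H](O)[C@@H](C)CCCC#C[Si](C)(C)C` | intermediate
8 | (2R,3S)-3-methyl-1,2-bis[(triethylsilyl)oxy]-8-(trimethylsilyl)oct-7-yne | `CC[Si](CC)(CC)OC[C@H](O[Si](CC)(CC)CC)[C@@H](C)CCCC#C[Si](C)(C)C` | intermediate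
9 | (2R,3S)-3-methyl-1,2-bis[(triethylsilyl)oxy]oct-7-yne | `CC[Si](CC)(CC)OC[C@H](O[Si](CC)(CC)CC)[C@@H](C)CCCC#C` | intermediate
10 | (2R,3S,7E)-8-iodo-3,7-dimethyl-1,2-bis[(triethylsilyl)oxy]oct-7-ene (East fragment, C7–C14) | `CC[Si](CC)(CC)OC[C@H](O[Si](CC)(CC)CC)[C@@H](C)CCC/C(C)=C/I` | intermediate
11 | but-3-yn-1-ol | `C#CCCO` | starting material
12 | allyl bromide | `C=CCBr` | starting material
13 | (3E)-3-methylhepta-3,6-dien-1-ol | `OCC/C(C)=C/CC=C` | intermediate
14 | 2-[(2R,3R)-2-methyl-3-(prop-2-en-1-yl)oxiran-2-yl]ethan-1-ol | `OCC[C@@]1(C)O[C@@H]1CC=C` | intermediate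
15 | 2-[(2R,3R)-2-methyl-3-(prop-2-en-1-yl)oxiran-2-yl]ethyl methanesulfonate | `CS(=O)(=O)OCC[C@@]1(C)O[C@@H]1CC=C` | intermediate
16 | (2R,3R)-2-(2-iodoethyl)-2-methyl-3-(prop-2-en-1-yl)oxirane (West fragment, C1–C6) | `ICC[C@@]1(C)O[C@@H]1CC=C` | intermediate
17 | open-chain (3R,4R,7E,12S,13R) C1–C14 epoxy triene, 13,14-bis-TES ether, terminal vinyl at C1 | `CC[Si](CC)(CC)OC[C@H](O[Si](CC)(CC)CC)[C@@H](C)CCC/C(C)=C/CC[C@@]1(C)O[C@@H]1CC=C` | intermediate
18 | methyl 2-(hydroxymethyl)acrylate | `C=C(CO)C(=O)OC` | starting material
19 | methyl 2-(hydroxymethyl)enoate of 17 (C2 chain trans to CO2Me) | `CC[Si](CC)(CC)OC[C@H](O[Si](CC)(CC)CC)[C@@H](C)CCC/C(C)=C/CC[C@@]1(C)O[C@@H]1C/C=C(/C(=O)OC)CO` | intermediate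
20 | corresponding (Z)-2-(bromomethyl)enoate | `CC[Si](CC)(CC)OC[C@H](O[Si](CC)(CC)CC)[C@@H](C)CCC/C(C)=C/CC[C@@]1(C)O[C@@H]1C/C=C(/C(=O)OC)CBr` | intermediate
21 | seco bromo aldehyde (C14 aldehyde, (13R)-OTES) | `O=C[C@H](O[Si](CC)(CC)CC)[C@@H](C)CCC/C(C)=C/CC[C@@]1(C)O[C@@H]1C/C=C(/C(=O)OC)CBr` | intermediate
22 | 13-O-deacetyl eupalmerin acetate | `C=C1C(=O)O[C@H]2[C@H](O)[C@@H](C)CCC/C(C)=C/CC[C@@]3(C)O[C@@H]3C[C@@H]12` | intermediate
23 | eupalmerin acetate | `C=C1C(=O)O[C@H]2[C@H](OC(C)=O)[C@@H](C)CCC/C(C)=C/CC[C@@]3(C)O[C@@H]3C[C@@H]12` | target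

## Summary

Total step count: 18.

Longest linear sequence: 12 steps (3 → 4 → 5 → 6 → 7 → 8 → 13 → 14 → 15 → 16 → 17 → 18; the path through steps 1–2 is also 12). This is two thirds of the total.

Steps most likely to fail:

1. **Step 17 (proposed new macrocyclising Cr-catalysed allylation).** The catalyst must override the anti (Felkin/Cornforth) preference of the α-silyloxy aldehyde, ring closure must beat oligomerisation, and the epoxide must survive the Lewis-acidic medium. Fallback with known chemistry: form C1–C14 intermolecularly by the indium-mediated aqueous Barbier reaction of the free 13-hydroxy aldehyde with a West-derived (Z)-2-(bromomethyl)enoate, where chelation control is established to give the 13,14-syn/1,14-cis array. The ring is then closed at C6–C7 by an intramolecular Pd-catalysed alkyl–alkenyl coupling.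

2. **Step 14 (cross-metathesis with a 1,1-disubstituted acrylate on a late intermediate).** Conversion and E/Z control are uncertain. Fallback: avoid metathesis by coupling the step-9 alkenylalane under Pd(0) with a pre-made methyl (E)-4-chloro-2-(silyloxymethyl)but-2-enoate in place of allyl bromide, so the enoate is present before Shi epoxidation. The fragments are then united by Negishi coupling of the ester-tolerant alkylzinc iodide.

3. **Step 13 (lithium–iodine exchange next to the epoxide, then B-alkyl Suzuki coupling).** The γ-epoxy alkyllithium may cyclise or be protonated before boron capture. Fallback: install the epoxide after fragment union. Couple 10 with a non-epoxidised C2-hydroxy (allylic alcohol) West fragment, then use hydroxyl-directed Sharpless epoxidation, which selects the allylic C3=C4 alkene over C7=C8. C2 is then homologated to the allyl group through the epoxy triflate and a vinyl cuprate.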